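**Plan**
- Retrosynthetic cuts: the angelate C–O bond, then C13–C14 and C12=C13 of the diene, then C5–C10 across the decalin, then C8–C9, and last C6–C7 and C1–C10.
- Enabling feature: C1 to C10 of rings A and B form a ten-membered periphery whose only cross-ring bond is C5–C10. C5 lies next to the C6 oxygen (carbonyl level, so C5 can act as an enol-type donor) and C10 is the methyl-bearing end of an E C1=C10 alkene.
- Forward order: a cyclohexanone (C1–C6) takes the C9–C12 alkenyl unit at C1 and the C7–C8 enol ether unit at C6. An anionic oxy-Cope rearrangement makes the ten-membered ring (C8–C9), a transannular ene reaction of the derived ketimine closes rings A and B together, and the side chain and ester follow.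
- Stereochemistry: C1 of the cyclohexanone comes from a stereoconvergent nickel coupling and is relayed to C8 and C9 through the chair oxy-Cope transition state (two Z alkenes). C10 and C5 arise in the transannular step (chair over chair, trans fusion), C6 by thermodynamic reduction, and 12Z from a Z iodoalkene and a Stille coupling.

Key step: step 8

Remark: labdane numbering (C1–C20) is used for every intermediate, the monocyclic ones included.
Assumption: the sense of induction of the nickel/bis(oxazoline) catalyst (step 3) and of the (S)-1-phenylethyl group (step 8) is taken as drawn; the mirror-image ligand or amine would be used if it proves opposite.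

**Step 1**
Reactants: 1 3-[(tert-butyldimethylsilyl)oxy]propanal
Product: 2 (Z)-tert-butyl[(4-iodopent-3-en-1-yl)oxy]dimethylsilane
Conditions: EtPPh3I, n-BuLi, THF, 0 °C; I2, −78 °C; NaN(SiMe3)2, −78 to −20 °C; then 1, −78 °C to rt
Reagents that add atoms: ethyltriphenylphosphonium iodide (CC[P+](c1ccccc1)(c1ccccc1)c1ccccc1.[I-]); iodine (II)
Why: Stork–Zhao-type Wittig olefination with the α-iodoethylidene ylide, which with an unbranched aldehyde at low temperature should give the Z trisubstituted iodoalkene (iodine cis to the chain).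

**Step 2**
Reactants: 3 3,3-dimethylcyclohexan-1-one
Product: 5 2-bromo-5,5-dimethylcyclohexan-1-one (racemic), via trimethylsilyl enol ether 4 (not isolated)
Conditions: LiN(iPr)2, THF, −78 °C; Me3SiCl; then N-bromosuccinimide, THF, −78 to 0 °C
Reagents that add atoms: N-bromosuccinimide (O=C1CCC(=O)N1Br); chlorotrimethylsilane (C[Si](C)(C)Cl; retained in 4 only)
Why: Kinetic deprotonation takes the less hindered methylene (away from the gem-dimethyl carbon) and the enol silane is brominated regiospecifically by N-bromosuccinimide; the new center is racemic by design.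

**Step 3**
Reactants: 2 (Z)-alkenyl iodide; 5 racemic α-bromo ketone
Product: 8 (2R)-2-[(2Z)-5-[(tert-butyldimethylsilyl)oxy]pent-2-en-2-yl]-5,5-dimethylcyclohexan-1-one, via alkenyllithium 6 (not isolated), via alkenylzirconocene chloride 7 (not isolated)
Conditions: 2, t-BuLi (2 equiv), Et2O, −78 °C; Cp2ZrCl2, THF, −78 to 0 °C; then 5, NiCl2(dme) (cat.), chiral bis(oxazoline) ligand, THF–diglyme, 10 °C
Reagents that add atoms: tert-butyllithium ([Li]C(C)(C)C; lithium in 6 only); zirconocene dichloride (Cl[Zr](Cl)(C1C=CC=C1)C1C=CC=C1; in 7 only)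
Why: Stereoconvergent nickel-catalysed Negishi-type coupling of a racemic α-bromo ketone with an alkenylzirconium reagent, in which both enantiomers pass through a radical and the chiral nickel complex sets the α-stereocenter (2R), while the neutral conditions keep the β,γ-alkene in place and its geometry is carried over with retention from the iodide.

**Step 4**
Reactants: 9 bromoacetone
Product: 10 (Z)-1-bromo-2-(methoxymethoxy)prop-1-ene
Conditions: KN(SiMe3)2, THF–DMPU, −78 °C (ketone added to the base); MeOCH2Cl, −78 to −20 °C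
Reagents that add atoms: chloromethyl methyl ether (COCCl)
Why: O-alkylation of a potassium enolate by a hard alkylating agent in a dipolar medium, with deprotonation on the more acidic CH2Br side and the Z enolate (bromine cis to oxygen) expected; any E isomer is harmless because its lithio derivative eliminates to propyne in step 5.

**Step 5**
Reactants: 10 (Z)-bromo enol ether; 8 (2R)-alkenyl ketone
Product: 12 (1R,2R)-2-[(2Z)-5-[(tert-butyldimethylsilyl)oxy]pent-2-en-2-yl]-1-[(1Z)-2-(methoxymethoxy)prop-1-en-1-yl]-5,5-dimethylcyclohexan-1-ol, via alkoxyvinyllithium 11 (not isolated)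
Conditions: 10, t-BuLi (2 equiv), Et2O, −78 °C; then 8 premixed with CeCl3, THF, −78 °C; aq. NH4Cl
Reagents that add atoms: tert-butyllithium ([Li]C(C)(C)C; lithium in 11 only)
Why: Bromine–lithium exchange with retention gives the cis-β-alkoxy vinyllithium, and its cerium-mediated 1,2-addition follows the equatorial trajectory, away from the axial methyl group at C4 and trans to the C1 alkenyl group, which sets the carbinol center (1R) with the two alkenyl groups trans-diequatorial and without enolising the ketone.

**Step 6**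
Reactants: 12 1,2-dialkenylcyclohexanol
Product: 13 (3R,4R,5E)-4-{2-[(tert-butyldimethylsilyl)oxy]ethyl}-3-(methoxymethoxy)-3,5,9,9-tetramethylcyclodec-5-en-1-one (C6 ketone, C8 and C9 set, E C1=C10)
Conditions: KN(SiMe3)2, 18-crown-6, THF, −40 to 0 °C; AcOH, THF, −78 °C
Reagents that add atoms: none
Why: Anionic oxy-Cope rearrangement through the single chair transition state open to the trans-diequatorial cyclohexane, in which C8–C9 forms and C6–C1 breaks, the equatorial ring tether at C1 gives the E alkene, and the Z enol ether (oxygen axial) and Z alkenyl group (chain axial) translate the ring stereocenters into 8R,9R; the methoxymethyl group cannot migrate to the alkoxide as a silyl group would, and the cold acidic quench limits β-elimination from the enolate.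

**Step 7**
Reactants: 13 cyclodecenone; 14 (S)-1-phenylethylamine
Product: 15 N-[(1S)-1-phenylethyl] ketimine of 13 (C=N isomers)
Conditions: Ti(OiPr)4, THF, rt to 50 °C; aqueous basic work-up, filtration
Reagents that add atoms: none
Why: Titanium-mediated condensation of a ketone with a primary amine under non-acidic conditions that spare the E-cyclodecene and the β-alkoxy ketone; no stereocenter is formed.

**Step 8**
Reactants: 15 ketimine
Product: 17 trans-decal-6-one (labdane numbering: 4,4,8β,10β-tetramethyl, 8α-methoxymethoxy, 9β-[2-(tert-butyldimethylsilyloxy)ethyl], 5α-H), via cyclised ketimine 16 (not isolated)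
Conditions: degassed mesitylene, 170 °C, sealed tube; then AcOH–NaOAc, THF–H2O, rt
Reagents that add atoms: water (O)
Why: Proposed new method: on heating, the ketimine equilibrates with its N–H enamines and only the C5=C6 enamine has a partner across the ring, so C5 adds to C10 while the N–H hydrogen passes to C1 in a six-centre ene (aza-Conia-ene) transition state, and the cyclised imine is then hydrolysed. The closest known reaction types are the thermal Conia-ene cyclisation of unsaturated ketones, the ene-like additions of secondary enamines from chiral imines to alkenes, and the transannular closures of (E)-cyclodecadienes to trans-decalins. The single C5–C10 bond closes ring B in a 6-exo-trig and ring A in a 6-endo-trig mode with respect to the C1=C10 alkene. C10 and C5 arise together from a chair-over-chair stacking of the E alkene and the enamine, which enforces the trans fusion; the C10 face is chosen by the conformer with the C9 chain and the C8 ether pseudo-equatorial and is reinforced by the (S)-1-phenylethyl group shielding the other enamine face, and C5 can still equilibrate to the trans-fused ketone after hydrolysis. The step needs C5–C10 bonding in place of the transannular carbonyl-ene closure (C6 to C1) that a free cyclodec-5-enone prefers on heating; the imine secures this because C=N is a poor enophile while its enamine is far more populated than a ketone enol, and regiochemistry needs no control because the C6=C7 enamine has no alkene within reach.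

**Step 9**
Reactants: 17 decalone
Product: 18 6α-alcohol (6α-OH, otherwise as 17)
Conditions: Li, NH3(l), THF, EtOH, −78 °C
Reagents that add atoms: none
Why: Dissolving-metal reduction of a hindered cyclohexanone, which under thermodynamic control gives the equatorial 6α-alcohol, whereas hydride delivery from the open α face would give the axial epimer.

**Step 10**
Reactants: 18 6α-alcohol; 19 angelic acid
Product: 21 6α-angelate (8α-OMOM, 12-OTBS), via mixed anhydride 20 (not isolated)
Conditions: 19, 2,4,6-trichlorobenzoyl chloride, Et3N, toluene, rt; then 18, 80 °C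
Reagents that add atoms: 2,4,6-trichlorobenzoyl chloride (O=C(Cl)c1c(Cl)cc(Cl)cc1Cl; in 20 only)
Why: Yamaguchi esterification through the mixed anhydride, run without a nucleophilic amine catalyst so that the angelate is not isomerised to the tiglate; the 6α-OH is the only free hydroxyl and no stereocenter is touched.

**Step 11**
Reactants: 21 silyl ether
Product: 22 primary alcohol (12-OH)
Conditions: HF·pyridine, pyridine, THF, 0 °C to rt
Reagents that add atoms: none
Why: Fluoride cleavage of the primary silyl ether under buffered conditions that leave the tertiary methoxymethyl ether and the angelate intact.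

**Step 12**
Reactants: 22 primary alcohol
Product: 23 C12 aldehyde
Conditions: Dess–Martin periodinane, CH2Cl2, 0 °C to rt
Reagents that add atoms: none
Why: Dess–Martin oxidation under near-neutral conditions; C9 is β to the new carbonyl and cannot epimerise.

**Step 13**
Reactants: 23 aldehyde
Product: 24 (12Z)-13-iodo alkene (C11 cis to iodine)
Conditions: EtPPh3I, n-BuLi, THF, 0 °C; I2, −78 °C; NaN(SiMe3)2, −78 to −20 °C; then 23, −78 °C to rt
Reagents that add atoms: ethyltriphenylphosphonium iodide (CC[P+](c1ccccc1)(c1ccccc1)c1ccccc1.[I-]); iodine (II)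
Why: Stork–Zhao-type Wittig olefination as in step 1, expected to give the Z iodoalkene, which fixes the 12Z geometry of the later diene.

**Step 14**
Reactants: 24 methoxymethyl ether
Product: 25 8α-alcohol (Z iodoalkene, 6α-angelate)
Conditions: ZnBr2, n-PrSH, CH2Cl2, 0 °C
Reagents that add atoms: none
Why: Lewis acid/thiol cleavage of the methoxymethyl acetal (transfer of the CH2OMe group to sulfur), a method that is fast also for tertiary ethers and is used here before the acid-sensitive diene exists.

**Step 15**
Reactants: 25 alkenyl iodide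
Product: 26 CNP0582767.2, (12Z)-6α-angeloyloxylabda-12,14-dien-8α-ol
Conditions: tributyl(vinyl)stannane, Pd(PPh3)4 (cat.), CuI, DMF, 40 °C
Reagents that add atoms: tributyl(vinyl)stannane (C=C[Sn](CCCC)(CCCC)CCCC)
Why: Stille cross-coupling of an alkenyl iodide with a vinylstannane, which keeps the alkene geometry and tolerates the free tertiary alcohol and the angelate.

**Compound list**
1 | 3-[(tert-butyldimethylsilyl)oxy]propanal | O=CCCO[Si](C)(C)C(C)(C)C | starting material
2 | (Z)-tert-butyl[(4-iodopent-3-en-1-yl)oxy]dimethylsilane | C/C(I)=C/CCO[Si](C)(C)C(C)(C)C | intermediate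
3 | 3,3-dimethylcyclohexan-1-one | CC1(C)CCCC(=O)C1 | starting material
4 | [(5,5-dimethylcyclohex-1-en-1-yl)oxy]trimethylsilane | C[Si](C)(C)OC1=CCCC(C)(C)C1 | intermediate
5 | 2-bromo-5,5-dimethylcyclohexan-1-one (racemic) | O=C1CC(C)(C)CCC1Br | intermediate
6 | [5-[(tert-butyldimethylsilyl)oxy]pent-2-en-2-yl]lithium (lithium cis to the CH2CH2O chain) | [Li]/C(C)=C\CCO[Si](C)(C)C(C)(C)C | intermediate
7 | chlorobis(cyclopentadienyl)[(2Z)-5-[(tert-butyldimethylsilyl)oxy]pent-2-en-2-yl]zirconium | C/C(=C/CCO[Si](C)(C)C(C)(C)C)[Zr](Cl)(C1C=CC=C1)C1C=CC=C1 | intermediate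
8 | (2R)-2-[(2Z)-5-[(tert-butyldimethylsilyl)oxy]pent-2-en-2-yl]-5,5-dimethylcyclohexan-1-one | O=C1CC(C)(C)CC[C@@H]1/C(C)=C\CCO[Si](C)(C)C(C)(C)C | intermediate
9 | bromoacetone | CC(=O)CBr | starting material
10 | (Z)-1-bromo-2-(methoxymethoxy)prop-1-ene | C/C(OCOC)=C/Br | intermediate
11 | [(1Z)-2-(methoxymethoxy)prop-1-en-1-yl]lithium | C/C(OCOC)=C/[Li] | intermediate
12 | (1R,2R)-2-[(2Z)-5-[(tert-butyldimethylsilyl)oxy]pent-2-en-2-yl]-1-[(1Z)-2-(methoxymethoxy)prop-1-en-1-yl]-5,5-dimethylcyclohexan-1-ol | COCO/C(C)=C\[C@@]1(O)CC(C)(C)CC[C@@H]1/C(C)=C\CCO[Si](C)(C)C(C)(C)C | intermediate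
13 | (3R,4R,5E)-4-{2-[(tert-butyldimethylsilyl)oxy]ethyl}-3-(methoxymethoxy)-3,5,9,9-tetramethylcyclodec-5-en-1-one | O=C1C[C@@](C)(OCOC)[C@H](CCO[Si](C)(C)C(C)(C)C)/C(C)=C/CCC(C)(C)C1 | intermediate
14 | (S)-1-phenylethylamine | C[C@H](N)c1ccccc1 | starting material
15 | N-[(1S)-1-phenylethyl] ketimine of 13 (C=N isomers) | C[C@H](N=C1C[C@@](C)(OCOC)[C@H](CCO[Si](C)(C)C(C)(C)C)/C(C)=C/CCC(C)(C)C1)c1ccccc1 | intermediate
16 | N-[(1S)-1-phenylethyl] ketimine of 17 | CC(C)(C)[Si](C)(C)OCC[C@@H]1[C@@]2(C)CCCC(C)(C)[C@@H]2C(=N[C@@H](C)c3ccccc3)C[C@@]1(C)OCOC | intermediate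
17 | trans-decal-6-one: 12-(tert-butyldimethylsilyloxy)-8α-(methoxymethoxy)-13,14,15,16-tetranorlabdan-6-one (5α-H, 9α-H, 10β-CH3) | CC(C)(C)[Si](C)(C)OCC[C@@H]1[C@@]2(C)CCCC(C)(C)[C@@H]2C(=O)C[C@@]1(C)OCOC | intermediate
18 | 6α-alcohol of 17 | CC(C)(C)[Si](C)(C)OCC[C@@H]1[C@@]2(C)CCCC(C)(C)[C@@H]2[C@@H](O)C[C@@]1(C)OCOC | intermediate
19 | angelic acid, (Z)-2-methylbut-2-enoic acid | C/C=C(/C)C(=O)O | starting material
20 | angelic 2,4,6-trichlorobenzoic anhydride | C/C=C(/C)C(=O)OC(=O)c1c(Cl)cc(Cl)cc1Cl | intermediate
21 | 6α-angelate of 18 | CC(C)(C)[Si](C)(C)OCC[C@@H]1[C@@]2(C)CCCC(C)(C)[C@@H]2[C@@H](OC(=O)/C(C)=C\C)C[C@@]1(C)OCOC | intermediate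
22 | 12-alcohol (6α-angelate, 8α-OMOM) | OCC[C@@H]1[C@@]2(C)CCCC(C)(C)[C@@H]2[C@@H](OC(=O)/C(C)=C\C)C[C@@]1(C)OCOC | intermediate
23 | 12-aldehyde (6α-angelate, 8α-OMOM) | O=CC[C@@H]1[C@@]2(C)CCCC(C)(C)[C@@H]2[C@@H](OC(=O)/C(C)=C\C)C[C@@]1(C)OCOC | intermediate
24 | (12Z)-13-iodo-14,15-dinorlabd-12-ene, 6α-angelate, 8α-OMOM | C/C(I)=C/C[C@@H]1[C@@]2(C)CCCC(C)(C)[C@@H]2[C@@H](OC(=O)/C(C)=C\C)C[C@@]1(C)OCOC | intermediate
25 | (12Z)-13-iodo-14,15-dinorlabd-12-en-8α-ol 6α-angelate | C/C(I)=C/C[C@@H]1[C@@]2(C)CCCC(C)(C)[C@@H]2[C@@H](OC(=O)/C(C)=C\C)C[C@@]1(C)O | intermediate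
26 | CNP0582767.2, (12Z)-6α-angeloyloxylabda-12,14-dien-8α-ol | C=C/C(C)=C\C[C@@H]1[C@@]2(C)CCCC(C)(C)[C@@H]2[C@@H](OC(=O)/C(C)=C\C)C[C@@]1(C)O | target

**Step count**
Total steps: 15. Longest linear sequence: 13 steps (steps 2, 3 and 5 to 15, from 3,3-dimethylcyclohexanone).

**Steps most likely to fail**

1. Step 8 (proposed new method).
   - What may go wrong: thermal β-elimination of the C8 alkoxy group through the C6=C7 enamine, closure on the wrong face of C10 (poor facial selectivity), or no closure below the decomposition temperature.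
   - Fallback (known chemistry), from 13 back to 17: epoxidation of the strained E alkene with mCPBA/NaHCO3 gives the 1,10-epoxy ketone F1. Kinetic enolisation (LiN(iPr)2, Me3SiCl, −78 °C) gives the C5 trimethylsilyl enol ether F2. BF3·OEt2 at −78 °C then opens the epoxide at C10 by transannular attack of C5 (Mukaiyama-type epoxide alkylation, anti opening, trans fusion) to give the 1β-hydroxy decalone F3. 1,1'-Thiocarbonyldiimidazole converts this into the imidazolylthiocarbonate F4, and Barton–McCombie reduction (Bu3SnH, AIBN, toluene, 90 °C) returns 17.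

2. Step 6.
   - What may go wrong: β-elimination of the C8 alkoxide from the potassium enolate before the quench, or leakage through a boat transition state that erodes the C8/C9 configuration.
   - Fallback, from 12 back to 13: the alcohol is silylated (Me3SiOTf, 2,6-lutidine) to the trimethylsilyl ether F5. A neutral thermal siloxy-Cope rearrangement (degassed o-xylene, 200–220 °C), in which no enolate is formed, gives the ten-membered silyl enol ether F6. Mild methanolysis (K2CO3, MeOH, 0 °C) then releases ketone 13.

3. Step 3.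
   - What may go wrong: low enantioselectivity or slow coupling with a cyclic secondary bromide and an α-branched alkenyl metal, and migration of the alkene into conjugation.
   - Fallback, from 3 and 2 back to 8: palladium-catalysed α-alkenylation of the lithium enolate of 3 with 2 (LiN(SiMe3)2, Pd2(dba)3, P(t-Bu)3, THF) gives the racemic ketone F7. Noyori-type asymmetric transfer hydrogenation with dynamic kinetic resolution (RuCl(p-cymene)(TsDPEN) as the enantiomer leading to the drawn configuration, HCO2H/Et3N) gives the cis-(1R,2R)-alcohol F8. Dess–Martin oxidation returns 8.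

**Further compounds**
F1 | step 8 | (1R,10R)-1,10-epoxide of 13 (trans epoxide, labdane numbering) | O=C1C[C@@](C)(OCOC)[C@H](CCO[Si](C)(C)C(C)(C)C)[C@@]2(C)O[C@@H]2CCC(C)(C)C1
F2 | step 8 | C5 trimethylsilyl enol ether of F1 | C[Si](C)(C)OC=1C[C@@](C)(OCOC)[C@H](CCO[Si](C)(C)C(C)(C)C)[C@@]2(C)O[C@@H]2CCC(C)(C)C=1
F3 | step 8 | 1β-hydroxy derivative of 17 | CC(C)(C)[Si](C)(C)OCC[C@@H]1[C@@]2(C)[C@H](O)CCC(C)(C)[C@@H]2C(=O)C[C@@]1(C)OCOC
F4 | step 8 | 1β-O-(imidazol-1-ylthiocarbonyl) derivative of F3 | CC(C)(C)[Si](C)(C)OCC[C@@H]1[C@@]2(C)[C@H](OC(=S)n3ccnc3)CCC(C)(C)[C@@H]2C(=O)C[C@@]1(C)OCOC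
F5 | step 6 | trimethylsilyl ether of 12 | COCO/C(C)=C\[C@@]1(O[Si](C)(C)C)CC(C)(C)CC[C@@H]1/C(C)=C\CCO[Si](C)(C)C(C)(C)C
F6 | step 6 | C6 trimethylsilyl enol ether of 13 (C6=C7, E C1=C10) | C[Si](C)(C)O/C1=C\[C@@](C)(OCOC)[C@H](CCO[Si](C)(C)C(C)(C)C)/C(C)=C/CCC(C)(C)C1
F7 | step 3 | racemic 2-[(2Z)-5-[(tert-butyldimethylsilyl)oxy]pent-2-en-2-yl]-5,5-dimethylcyclohexan-1-one | O=C1CC(C)(C)CCC1/C(C)=C\CCO[Si](C)(C)C(C)(C)C
F8 | step 3 | (1R,2R)-2-[(2Z)-5-[(tert-butyldimethylsilyl)oxy]pent-2-en-2-yl]-5,5-dimethylcyclohexan-1-ol (cis) | O[C@@H]1CC(C)(C)CC[C@@H]1/C(C)=C\CCO[Si](C)(C)C(C)(C)C
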